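I kept books on the charge.

| flask | starting material | remark | time |
|---|---|---|---|
| autumn | 0.025 M | run made earlier |  |
| spring | 0.10 M | run made earlier |  |
| flask | 0.050 M |  | 15 h |

| run | time / h | target / % | over-reaction product / % | starting material / % |
|---|---|---|---|---|
| autumn | 1.00 | 8.9 | 7.0 | 10.7 |
| autumn | 1.50 | 8.1 | 11.0 | 9.1 |
| autumn | 2.50 | 7.2 | 18.8 | 8.4 |
| autumn | 4.00 | 7.3 | 28.0 | 7.9 |
| autumn | 8.00 | 4.5 | 48.9 | 6.2 |
| autumn | 12.0 | 3.0 | 64.7 | 3.4 |
| spring | 0.833 | 9.6 | 7.0 | 10.2 |
| spring | 2.50 | 8.1 | 18.9 | 9.2 |
| spring | 4.00 | 6.8 | 30.3 | 8.0 |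
| spring | 6.00 | 4.8 | 39.1 | 5.7 |
| spring | 10.0 | 3.5 | 58.2 | 5.3 |
| spring | 12.0 | 3.7 | 64.3 | 4.5 |

(readings scatter by 0.5 percentage points)

- share of target in target plus over-reaction product at 2.0 min
- share of target in target plus over-reaction product at 40 min
- share of target in target plus over-reaction product at 15 h



**The entries.** At 12.0 h the autumn run held over-reaction product 64.7%, target 3.0% and starting material 3.4%, so an unseen entry of 28.9% closes its books. The spring run, with a charge 4.00 times larger, read 64.3%, 3.7% and 4.5%, so I booked everything in percent of charge.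

**My reckoning.** I took all that was not yet product as one pool keeping fixed shares (a pre-equilibrium). From both runs at 12.0 h I read 9.44% for f, the pool share: target divided by what is not yet product. The product readings gave a drain constant λ of 0.0863 h⁻¹, the pool after time t being exp(−λt). For the flask at 15 h the pool is 27.4%, so product is 72.6%, target 2.59% and the share 3.44%. The two earlier times fall before the first reading at 0.833 h, so I booked nothing there.

**The forecast.** It gave 95%, 68% and 3.5%, a little above mine at the end, on grounds of “fast equilibration among starting material, target and reservoir”.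

**The flask.** The flask gave 98.8%, 65.8% and 3.59%.

    starting material ⇌ intermediate A (K = 0.900, k = 0.00185 s⁻¹)
    intermediate A ⇌ intermediate B (K = 0.400, k = 0.00113 s⁻¹)
    starting material ⇌ intermediate C (K = 4.60, k = 0.00470 s⁻¹)
    intermediate B ⇌ target (K = 2.90, k = 0.00227 s⁻¹)
    target ⇌ intermediate A (k = 0.00254 s⁻¹)
    target → over-reaction product (k = 2.48 × 10⁻⁴ s⁻¹)
    starting material ⇌ dormant form (K = 1.42, k = 0.00120 s⁻¹)

**Two half-lives.** At 3.01 h in the flask, target had a half-life of 0.076 h by the forward step to intermediate A alone and 0.78 h by the step to over-reaction product, the second ten times the first. At 7.50 h, with product at 46.9%, f gives target 5.01%, and the flask held 5.10%.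

**A larger charge.** For a flask with 0.20 M, charge enters no entry of my reckoning, so f and λ again give 3.44%. The computed share there is 3.59%.

The earlier runs and the new flask were generated by integration from invented constants; scatter was added.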